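**Retrosynthetic overview**
1. Target 24 comes from 23 by O4 demethylation, 23 from 21 by bridgehead lithiation and benzoylation at C1, and the C7 prenyl group of 21 from the C7 formyl group of 18 by two Wittig reactions.
2. The strategy rests on C8: in ring A (C1–C8–C7–C6–C5–C9) it is a single CH2 between bridgehead C1 and stereocentre C7. It is treated as a formaldehyde carbon placed on the dione carbon C1 of ring B (C1–C2–C3–C4–C5–C9) as a Mannich base and then attacked by C7, the α-carbon of an aldehyde carried on C6 (15 → 18, C7–C8 bond, ring A).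
3. Precursor 15 comes from ester aldehyde 12 by a fluoride-triggered decarboxylative Mannich reaction; the C1 ester blocks C1 until the aldehyde exists.
4. The C5 quaternary centre (prenyl plus CMe2CH=CH2) comes from a dearomative Claisen rearrangement of aryl prenyl ether 7; the vinyl group becomes CH2CHO by hydroboration and oxidation; the single enantiomer is taken by resolution of 10.
5. Ring order: benzene ring of 1 → dearomatised ring B (step 5) → ring A (step 10).

Key step: step 10

Assumption: the numbering C1–C9 above is used throughout; enolised ring-B compounds are drawn as one tautomer (C9 enol, C2 ketone), and CIP descriptors refer to the tautomer drawn, so the same spatial arrangement at C5 is S in 11–15 and R once C9 is a ketone.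

**Route**

Step 1
Reactants: 1 2,4,6-trihydroxybenzoic acid; 2 2-(trimethylsilyl)ethanol
Product: 3 2-(trimethylsilyl)ethyl 2,4,6-trihydroxybenzoate
Conditions: PPh3, DIAD, THF, 0 °C to rt
Reagents that add atoms: none
Why: Mitsunobu esterification, in which the carboxylic acid, far more acidic than the hydrogen-bonded phenols, is the pronucleophile alkylated by the activated primary alcohol without heating the decarboxylation-prone acid.

Step 2
Reactants: 3 2-(trimethylsilyl)ethyl 2,4,6-trihydroxybenzoate; 4 prenyl bromide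
Product: 5 2-(trimethylsilyl)ethyl 2,4,6-trihydroxy-3,5-bis(3-methylbut-2-en-1-yl)benzoate
Conditions: prenyl bromide (2.2 equiv in all), 10% aq. KOH, 0 °C
Reagents that add atoms: prenyl bromide (second equivalent of 4), CC(C)=CCBr
Why: Two successive C-alkylations of the phloroglucinol phenoxide in water (Friedel–Crafts-type prenylation of the ambident anion), one per equivalent of prenyl bromide, should take place at the two free ring carbons, the ester of the polyanion being inert to hydroxide at 0 °C.

Step 3
Reactants: 5 2-(trimethylsilyl)ethyl 2,4,6-trihydroxy-3,5-bis(3-methylbut-2-en-1-yl)benzoate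
Product: 6 2-(trimethylsilyl)ethyl 2,6-dihydroxy-4-methoxy-3,5-bis(3-methylbut-2-en-1-yl)benzoate
Conditions: Me2SO4 (1.05 equiv), K2CO3, acetone, rt
Reagents that add atoms: dimethyl sulfate, COS(=O)(=O)OC
Why: Williamson ether synthesis at O4, the most acidic phenol (para to the ester) and the only one not hydrogen-bonded to the ester.

Step 4
Reactants: 6 2-(trimethylsilyl)ethyl 2,6-dihydroxy-4-methoxy-3,5-bis(3-methylbut-2-en-1-yl)benzoate; 4 prenyl bromide
Product: 7 2-(trimethylsilyl)ethyl 2-hydroxy-4-methoxy-3,5-bis(3-methylbut-2-en-1-yl)-6-[(3-methylbut-2-en-1-yl)oxy]benzoate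
Conditions: K2CO3, DMF, rt
Reagents that add atoms: none
Why: Williamson O-alkylation in a dipolar aprotic solvent favours oxygen over carbon, and the two hydroxyls are equivalent, the remaining one being deactivated by its hydrogen bond to the ester once the first is alkylated.

Step 5
Reactants: 7 2-(trimethylsilyl)ethyl 2-hydroxy-4-methoxy-3,5-bis(3-methylbut-2-en-1-yl)-6-[(3-methylbut-2-en-1-yl)oxy]benzoate
Product: 8 racemic 2-(trimethylsilyl)ethyl 2-hydroxy-4-methoxy-3-(2-methylbut-3-en-2-yl)-3,5-bis(3-methylbut-2-en-1-yl)-6-oxocyclohexa-1,4-diene-1-carboxylate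
Conditions: Eu(fod)3 (10 mol %; fod = 6,6,7,7,8,8,8-heptafluoro-2,2-dimethyloctane-3,5-dionate), CHCl3, 40 °C; used at once
Reagents that add atoms: none
Why: Aromatic Claisen rearrangement with dearomatisation, accelerated by the europium chelate between ester carbonyl and ether oxygen: the [3,3] shift to the prenyl-bearing ortho carbon gives a dienone that cannot re-aromatise and is held as an enolised β-keto ester, whereas a shift to the ester-bearing carbon is reversible and unstabilised; C5 forms as a racemate, and the mild temperature is meant to outrun a Cope shift of the 1,1-dimethylallyl group on to C3.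

Step 6
Reactants: 8 racemic 2-(trimethylsilyl)ethyl 2-hydroxy-4-methoxy-3-(2-methylbut-3-en-2-yl)-3,5-bis(3-methylbut-2-en-1-yl)-6-oxocyclohexa-1,4-diene-1-carboxylate
Product: 10 racemic 2-(trimethylsilyl)ethyl 2-hydroxy-3-(4-hydroxy-2-methylbutan-2-yl)-4-methoxy-3,5-bis(3-methylbut-2-en-1-yl)-6-oxocyclohexa-1,4-diene-1-carboxylate, via bis-boron adduct 9 (not isolated)
Conditions: 9-BBN (2.5 equiv), THF, 0 °C to rt; then NaBO3·4H2O, THF/H2O, rt
Reagents that add atoms: sodium perborate (used as tetrahydrate), [Na+].[O-]OB=O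
Why: Brown hydroboration–oxidation, in which 9-BBN adds to the terminal carbon of the monosubstituted vinyl group and leaves the trisubstituted prenyl alkenes, the enol first taking up one equivalent as an O-boron chelate that also shields the ring carbonyls, and perborate oxidising the C–B bond near neutrality.

Step 7
Reactants: 10 racemic 2-(trimethylsilyl)ethyl 2-hydroxy-3-(4-hydroxy-2-methylbutan-2-yl)-4-methoxy-3,5-bis(3-methylbut-2-en-1-yl)-6-oxocyclohexa-1,4-diene-1-carboxylate
Product: 11 2-(trimethylsilyl)ethyl (3S)-2-hydroxy-3-(4-hydroxy-2-methylbutan-2-yl)-4-methoxy-3,5-bis(3-methylbut-2-en-1-yl)-6-oxocyclohexa-1,4-diene-1-carboxylate (ring C3 is core C5)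
Conditions: preparative SFC, amylose tris(3,5-dimethylphenylcarbamate) phase, CO2/MeOH
Reagents that add atoms: none
Why: Resolution by chromatography on a chiral stationary phase selects the C5 configuration on a stable intermediate with a polar handle, since no enantioselective dearomative Claisen rearrangement is established for phloroglucinol benzoates; the configuration is to be confirmed by X-ray analysis of a 4-bromobenzoate of the primary alcohol.

Step 8
Reactants: 11 2-(trimethylsilyl)ethyl (3S)-2-hydroxy-3-(4-hydroxy-2-methylbutan-2-yl)-4-methoxy-3,5-bis(3-methylbut-2-en-1-yl)-6-oxocyclohexa-1,4-diene-1-carboxylate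
Product: 12 2-(trimethylsilyl)ethyl (3S)-2-hydroxy-4-methoxy-3-(2-methyl-4-oxobutan-2-yl)-3,5-bis(3-methylbut-2-en-1-yl)-6-oxocyclohexa-1,4-diene-1-carboxylate
Conditions: Dess–Martin periodinane, pyridine, CH2Cl2, 0 °C to rt
Reagents that add atoms: none
Why: Dess–Martin oxidation of the primary alcohol stops at the aldehyde, and because C1 still carries the ester the enolised tricarbonyl unit has no free nucleophilic carbon to condense with the new aldehyde.

Step 9
Reactants: 12 2-(trimethylsilyl)ethyl (3S)-2-hydroxy-4-methoxy-3-(2-methyl-4-oxobutan-2-yl)-3,5-bis(3-methylbut-2-en-1-yl)-6-oxocyclohexa-1,4-diene-1-carboxylate; 13 N,N-dimethylmethyleneiminium iodide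
Product: 15 3-{(1S)-3-[(dimethylamino)methyl]-2-hydroxy-6-methoxy-1,5-bis(3-methylbut-2-en-1-yl)-4-oxocyclohexa-2,5-dien-1-yl}-3-methylbutanal, via carboxylic acid 14 (not isolated)
Conditions: Bu4NF (3 equiv), THF, 0 °C to rt; then 13 (1.5 equiv), 0 °C; pH 8 buffer work-up; used crude
Reagents that add atoms: none
Why: Fluoride-induced fragmentation of the 2-(trimethylsilyl)ethyl ester followed by a decarboxylative Mannich reaction, in which the β-keto carboxylate is aminomethylated at C1 with loss of CO2, so that C1 passes from ester-blocked to aminomethyl-substituted without standing free beside the aldehyde, whose α-carbon does not compete at 0 °C.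

Step 10
Reactants: 15 3-{(1S)-3-[(dimethylamino)methyl]-2-hydroxy-6-methoxy-1,5-bis(3-methylbut-2-en-1-yl)-4-oxocyclohexa-2,5-dien-1-yl}-3-methylbutanal
Product: 18 (1S,5R,7R)-4-methoxy-6,6-dimethyl-3,5-bis(3-methylbut-2-en-1-yl)-2,9-dioxobicyclo[3.3.1]non-3-ene-7-carbaldehyde, via methylene-dione enamine 16 (not isolated), via bicyclic enamine 17 (not isolated)
Conditions: pyrrolidine (1.2 equiv), AcOH (1.2 equiv), MeCN (0.005 M), 40 °C, N2 purge; then aq. NaOAc/AcOH buffer, rt
Reagents that add atoms: water, O
Why: Proposed new method: the ammonium enolate form of 15 expels dimethylamine (E1cB) to give the 2-methylene-1,3-dione while pyrrolidine condenses with the aldehyde, so that 16 holds a nucleophilic enamine carbon (C7) and an electrophilic exocyclic methylene (C8) on the same face of ring B, and C7 adds to C8 in a 6-endo-trig closure of ring A (the C1=C8 bond lies inside the new ring), the closest known reaction type being the secondary-amine-catalysed Michael addition of aldehydes to alkylidene 1,3-dicarbonyl compounds generated in situ, which has not been used to close a bridged ring. Because the electron pair arrives at bridgehead C1 in an exo orbital that overlaps only partly with the C2 carbonyl and not with the C9 carbonyl, a free enolate is not expected; ring B should fold at C9 so that C8 tilts towards C6, and C–C bond formation is coupled to protonation of C1 from the exo face by pyrrolidinium acetate, antiperiplanar to the new C7–C8 bond (the reverse of an E2-type retro-Michael reaction). C1 is set by C5, since the C6 tether can deliver C7 to C8 only across the ring-B face that carries it, which places the bridgehead hydrogen exo. C7 is set thermodynamically, the formyl group equilibrating through enamine 17 to the exo (equatorial) position of chair ring A, away from ring B and its C3 substituent. The step needs intramolecular C–C bond formation to win over amine re-addition, bimolecular Michael addition and O-cyclisation: amine adducts at C8 are reversible, high dilution and purging of dimethylamine hold back bimolecular paths, the gem-dimethyl group at C6 keeps the enamine over ring B, and hetero-Diels–Alder closure through O2 or O9 would need a bridgehead C=C bond. Bicycle 18 should also be the thermodynamic sink, because any retro-Michael opening to the C1–H dione and the 2-substituted acrolein closes again to the same skeleton.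

Step 11
Reactants: 18 (1S,5R,7R)-4-methoxy-6,6-dimethyl-3,5-bis(3-methylbut-2-en-1-yl)-2,9-dioxobicyclo[3.3.1]non-3-ene-7-carbaldehyde
Product: 19 (1S,5R,7S)-4-methoxy-7-(2-methoxyethenyl)-6,6-dimethyl-3,5-bis(3-methylbut-2-en-1-yl)bicyclo[3.3.1]non-3-ene-2,9-dione (E/Z mixture)
Conditions: Ph3P+CH2OMe Cl−, KN(SiMe3)2, THF, 0 °C; then 18, −78 to 0 °C
Reagents that add atoms: (methoxymethyl)triphenylphosphonium chloride, COC[P+](c1ccccc1)(c1ccccc1)c1ccccc1.[Cl-]
Why: Wittig reaction of the unstabilised methoxymethylidene ylide, which should add to the aldehyde far faster than to the vinylogous-ester C2 carbonyl or the C9 ketone flanked by two bridgeheads, the low temperature limiting deprotonation at C7 and leaving its configuration as set.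

Step 12
Reactants: 19 (1S,5R,7S)-4-methoxy-7-(2-methoxyethenyl)-6,6-dimethyl-3,5-bis(3-methylbut-2-en-1-yl)bicyclo[3.3.1]non-3-ene-2,9-dione
Product: 20 2-[(1S,5R,7S)-4-methoxy-6,6-dimethyl-3,5-bis(3-methylbut-2-en-1-yl)-2,9-dioxobicyclo[3.3.1]non-3-en-7-yl]acetaldehyde
Conditions: 1 M HCl, THF, 0 °C to rt
Reagents that add atoms: water, O
Why: Acid-catalysed enol ether hydrolysis, the simple alkyl enol ether being protonated at carbon far more readily than the cross-conjugated C4 vinylogous ester, while dilute acid at low temperature leaves the prenyl groups and C7 untouched.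

Step 13
Reactants: 20 2-[(1S,5R,7S)-4-methoxy-6,6-dimethyl-3,5-bis(3-methylbut-2-en-1-yl)-2,9-dioxobicyclo[3.3.1]non-3-en-7-yl]acetaldehyde
Product: 21 (1S,5R,7R)-4-methoxy-6,6-dimethyl-3,5,7-tris(3-methylbut-2-en-1-yl)bicyclo[3.3.1]non-3-ene-2,9-dione
Conditions: i-PrPPh3+ I−, n-BuLi, THF, 0 °C; then 20, −78 to 0 °C
Reagents that add atoms: isopropyltriphenylphosphonium iodide, CC(C)[P+](c1ccccc1)(c1ccccc1)c1ccccc1.[I-]
Why: Wittig olefination with the isopropylidene ylide turns the CH2CHO group into the C7 prenyl group, the aldehyde being the only carbonyl reactive enough for this hindered ylide.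

Step 14
Reactants: 21 (1S,5R,7R)-4-methoxy-6,6-dimethyl-3,5,7-tris(3-methylbut-2-en-1-yl)bicyclo[3.3.1]non-3-ene-2,9-dione
Product: 23 (1R,5R,7R)-1-benzoyl-4-methoxy-6,6-dimethyl-3,5,7-tris(3-methylbut-2-en-1-yl)bicyclo[3.3.1]non-3-ene-2,9-dione, via bridgehead lithium enolate 22 (not isolated)
Conditions: LiN(i-Pr)2 (2 equiv), THF, −78 °C; then PhCOCl, −78 to −40 °C
Reagents that add atoms: benzoyl chloride, O=C(Cl)c1ccccc1
Why: Bridgehead lithiation–acylation, C1–H being the only proton α to the C2 carbonyl (C3 and C5 are fully substituted), its partial overlap with C2=O allowing deprotonation to a pyramidal bridgehead enolate that can only C-acylate, with retention enforced by the bicycle (the descriptor changes from S to R only through CIP priorities).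

Step 15
Reactants: 23 (1R,5R,7R)-1-benzoyl-4-methoxy-6,6-dimethyl-3,5,7-tris(3-methylbut-2-en-1-yl)bicyclo[3.3.1]non-3-ene-2,9-dione
Product: 24 (1S,5R,7R)-1-benzoyl-2-hydroxy-6,6-dimethyl-3,5,7-tris(3-methylbut-2-en-1-yl)bicyclo[3.3.1]non-2-ene-4,9-dione (CNP0284108.1)
Conditions: LiCl, DMSO, 120 °C; dilute HCl work-up
Reagents that add atoms: none
Why: SN2 demethylation of the vinylogous methyl ester by chloride (Krapcho-type) should release the enolised β-diketone of the target without touching a stereocentre.

**Compound list**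
1 | 2,4,6-trihydroxybenzoic acid | O=C(O)c1c(O)cc(O)cc1O | starting material
2 | 2-(trimethylsilyl)ethanol | C[Si](C)(C)CCO | starting material
3 | 2-(trimethylsilyl)ethyl 2,4,6-trihydroxybenzoate | C[Si](C)(C)CCOC(=O)c1c(O)cc(O)cc1O | intermediate
4 | prenyl bromide (1-bromo-3-methylbut-2-ene) | CC(C)=CCBr | starting material
5 | 2-(trimethylsilyl)ethyl 2,4,6-trihydroxy-3,5-bis(3-methylbut-2-en-1-yl)benzoate | C[Si](C)(C)CCOC(=O)c1c(O)c(CC=C(C)C)c(O)c(CC=C(C)C)c1O | intermediate
6 | 2-(trimethylsilyl)ethyl 2,6-dihydroxy-4-methoxy-3,5-bis(3-methylbut-2-en-1-yl)benzoate | C[Si](C)(C)CCOC(=O)c1c(O)c(CC=C(C)C)c(OC)c(CC=C(C)C)c1O | intermediate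
7 | 2-(trimethylsilyl)ethyl 2-hydroxy-4-methoxy-3,5-bis(3-methylbut-2-en-1-yl)-6-[(3-methylbut-2-en-1-yl)oxy]benzoate | C[Si](C)(C)CCOC(=O)c1c(O)c(CC=C(C)C)c(OC)c(CC=C(C)C)c1OCC=C(C)C | intermediate
8 | racemic 2-(trimethylsilyl)ethyl 2-hydroxy-4-methoxy-3-(2-methylbut-3-en-2-yl)-3,5-bis(3-methylbut-2-en-1-yl)-6-oxocyclohexa-1,4-diene-1-carboxylate | CC(C)=CCC=1C(=O)C(C(=O)OCC[Si](C)(C)C)=C(O)C(CC=C(C)C)(C(C)(C)C=C)C=1OC | intermediate
9 | racemic bis-boron adduct of 8: enol O–(9-BBN) and terminal C–(9-BBN) on the former vinyl group | CC(C)=CCC=1C(=O)C(C(=O)OCC[Si](C)(C)C)=C(OB2C3CCCC2CCC3)C(CC=C(C)C)(C(C)(C)CCB2C3CCCC2CCC3)C=1OC | intermediate (not isolated)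
10 | racemic 2-(trimethylsilyl)ethyl 2-hydroxy-3-(4-hydroxy-2-methylbutan-2-yl)-4-methoxy-3,5-bis(3-methylbut-2-en-1-yl)-6-oxocyclohexa-1,4-diene-1-carboxylate | CC(C)=CCC=1C(=O)C(C(=O)OCC[Si](C)(C)C)=C(O)C(CC=C(C)C)(C(C)(C)CCO)C=1OC | intermediate
11 | 2-(trimethylsilyl)ethyl (3S)-2-hydroxy-3-(4-hydroxy-2-methylbutan-2-yl)-4-methoxy-3,5-bis(3-methylbut-2-en-1-yl)-6-oxocyclohexa-1,4-diene-1-carboxylate | CC(C)=CCC=1C(=O)C(C(=O)OCC[Si](C)(C)C)=C(O)[C@](CC=C(C)C)(C(C)(C)CCO)C=1OC | intermediate
12 | 2-(trimethylsilyl)ethyl (3S)-2-hydroxy-4-methoxy-3-(2-methyl-4-oxobutan-2-yl)-3,5-bis(3-methylbut-2-en-1-yl)-6-oxocyclohexa-1,4-diene-1-carboxylate | CC(C)=CCC=1C(=O)C(C(=O)OCC[Si](C)(C)C)=C(O)[C@](CC=C(C)C)(C(C)(C)CC=O)C=1OC | intermediate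
13 | N,N-dimethylmethyleneiminium iodide (Eschenmoser's salt) | C=[N+](C)C.[I-] | starting material
14 | (3S)-2-hydroxy-4-methoxy-3-(2-methyl-4-oxobutan-2-yl)-3,5-bis(3-methylbut-2-en-1-yl)-6-oxocyclohexa-1,4-diene-1-carboxylic acid (present as its tetrabutylammonium salt) | CC(C)=CCC=1C(=O)C(C(=O)O)=C(O)[C@](CC=C(C)C)(C(C)(C)CC=O)C=1OC | intermediate (not isolated)
15 | 3-{(1S)-3-[(dimethylamino)methyl]-2-hydroxy-6-methoxy-1,5-bis(3-methylbut-2-en-1-yl)-4-oxocyclohexa-2,5-dien-1-yl}-3-methylbutanal (key-step precursor; core C5 S) | CC(C)=CCC=1C(=O)C(CN(C)C)=C(O)[C@](CC=C(C)C)(C(C)(C)CC=O)C=1OC | intermediate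
16 | (5R)-ring-B 2-methylene-1,3-dione (C1=CH2, C2 and C9 ketones, C3=C4 methyl enol ether) carrying the E-pyrrolidine enamine of the C6 aldehyde | CC(C)=CCC=1C(=O)C(=C)C(=O)[C@](CC=C(C)C)(C(C)(C)/C=C/N2CCCC2)C=1OC | intermediate (not isolated)
17 | (1S,5R)-4-methoxy-6,6-dimethyl-3,5-bis(3-methylbut-2-en-1-yl)-7-(pyrrolidin-1-ylmethylidene)bicyclo[3.3.1]non-3-ene-2,9-dione | CC(C)=CCC=1C(=O)[C@@H]2CC(=CN3CCCC3)C(C)(C)[C@](CC=C(C)C)(C=1OC)C2=O | intermediate (not isolated)
18 | (1S,5R,7R)-4-methoxy-6,6-dimethyl-3,5-bis(3-methylbut-2-en-1-yl)-2,9-dioxobicyclo[3.3.1]non-3-ene-7-carbaldehyde (key-step product) | CC(C)=CCC=1C(=O)[C@@H]2C[C@@H](C=O)C(C)(C)[C@](CC=C(C)C)(C=1OC)C2=O | intermediate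
19 | (1S,5R,7S)-4-methoxy-7-(2-methoxyethenyl)-6,6-dimethyl-3,5-bis(3-methylbut-2-en-1-yl)bicyclo[3.3.1]non-3-ene-2,9-dione (E/Z mixture) | CC(C)=CCC=1C(=O)[C@@H]2C[C@@H](C=COC)C(C)(C)[C@](CC=C(C)C)(C=1OC)C2=O | intermediate
20 | 2-[(1S,5R,7S)-4-methoxy-6,6-dimethyl-3,5-bis(3-methylbut-2-en-1-yl)-2,9-dioxobicyclo[3.3.1]non-3-en-7-yl]acetaldehyde | CC(C)=CCC=1C(=O)[C@@H]2C[C@@H](CC=O)C(C)(C)[C@](CC=C(C)C)(C=1OC)C2=O | intermediate
21 | (1S,5R,7R)-4-methoxy-6,6-dimethyl-3,5,7-tris(3-methylbut-2-en-1-yl)bicyclo[3.3.1]non-3-ene-2,9-dione | CC(C)=CCC=1C(=O)[C@@H]2C[C@@H](CC=C(C)C)C(C)(C)[C@](CC=C(C)C)(C=1OC)C2=O | intermediate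
22 | C1-lithio derivative (bridgehead lithium enolate) of 21 | CC(C)=CCC=1C(=O)[C@]2([Li])C[C@@H](CC=C(C)C)C(C)(C)[C@](CC=C(C)C)(C=1OC)C2=O | intermediate (not isolated)
23 | (1R,5R,7R)-1-benzoyl-4-methoxy-6,6-dimethyl-3,5,7-tris(3-methylbut-2-en-1-yl)bicyclo[3.3.1]non-3-ene-2,9-dione | CC(C)=CCC=1C(=O)[C@]2(C(=O)c3ccccc3)C[C@@H](CC=C(C)C)C(C)(C)[C@](CC=C(C)C)(C=1OC)C2=O | intermediate
24 | (1S,5R,7R)-1-benzoyl-2-hydroxy-6,6-dimethyl-3,5,7-tris(3-methylbut-2-en-1-yl)bicyclo[3.3.1]non-2-ene-4,9-dione (CNP0284108.1) | CC(C)=CCC1=C(O)[C@]2(C(=O)c3ccccc3)C[C@@H](CC=C(C)C)C(C)(C)[C@](CC=C(C)C)(C1=O)C2=O | target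

**Step count and risk**
Total step count: 15. Longest linear sequence: 15 steps (from 1 to 24).

The three steps most likely to fail:

1. Step 10 (key step). The ring closure may stall because the electron pair has to arrive at a bridgehead carbon; reversible amine adducts at C8, bimolecular Michael addition of one enamine to the methylene dione of another molecule and oligomerisation would then consume the material. The fallback uses known chemistry and reverses the polarity of the closure so that ring A closes through the C1–C8 bond. It sets out from 12: Eschenmoser's salt and Et3N in CH2Cl2 aminomethylate the aldehyde α-carbon C7 while the ester still blocks C1, giving the C7 Mannich base F1, which loses dimethylamine in the flask to give the 2-substituted acrolein F2. Bu4NF in THF then cleaves the ester; the enal carboxylic acid F3 loses CO2, and the dione enolate released at C1 adds to the enal terminus C8. This is an intramolecular Michael addition of a dearomatised acylphloroglucinol to an α-substituted acrolein, the ring-forming event of the alkylative dearomatisation–annulation route to bicyclo[3.3.1]nonane-7-carbaldehydes. Protonation and base-mediated equilibration of the formyl group to the exo position should give 18, where the route is rejoined.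

2. Step 5. The allyl fragment may migrate to the ester-bearing ortho carbon C1, may be lost by Lewis-acid ionisation of the prenyl ether, or, once on C5, may move on to C3 by a Cope shift. The fallback lets O4 carry the migrating group. It sets out from 5: O-prenylation of the most acidic phenol O4 (prenyl bromide, K2CO3, acetone) gives the 4-O-prenyl ether F4, whose two ortho carbons are the same prenyl-bearing carbon, so that an uncatalysed Claisen rearrangement (toluene, 80 °C) has no regiochemical choice and needs no Lewis acid; it gives the racemic 4-hydroxy dienone F5. Methylation of its free vinylogous-acid oxygen O4 with Me3SiCHN2 (MeOH/toluene), the O2 regioisomer being removed if it forms, gives 8, where the route is rejoined and the dienone is again taken into step 6 without delay.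

3. Step 9. During the fluoride treatment the aldehyde sits in a basic medium beside an enolate; aldol-type condensation, or reaction of a free C1–H dione with the aldehyde if CO2 is lost before the iminium salt arrives, may erode the material. The fallback aminomethylates before the aldehyde exists. It sets out from 11 (step 8 is left out): Bu4NF in THF, then Eschenmoser's salt, give through the carboxylic acid alcohol F6 the amino alcohol F7. Oxidation of its primary alcohol with (n-Pr4N)RuO4 and N-methylmorpholine N-oxide (4 Å sieves, CH2Cl2), the amine being masked as the internal ammonium enolate, gives 15, where the route is rejoined.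

Further compounds
F1 | step 10 | 2-(trimethylsilyl)ethyl ester of the C7 Mannich base of 12 (C7 bearing CH2NMe2 and CHO; C7 epimers; not isolated) | CC(C)=CCC=1C(=O)C(C(=O)OCC[Si](C)(C)C)=C(O)[C@](CC=C(C)C)(C(C)(C)C(CN(C)C)C=O)C=1OC
F2 | step 10 | 2-(trimethylsilyl)ethyl (3S)-2-hydroxy-4-methoxy-3-(2-methyl-3-methylidene-4-oxobutan-2-yl)-3,5-bis(3-methylbut-2-en-1-yl)-6-oxocyclohexa-1,4-diene-1-carboxylate | CC(C)=CCC=1C(=O)C(C(=O)OCC[Si](C)(C)C)=C(O)[C@](CC=C(C)C)(C(C)(C)C(=C)C=O)C=1OC
F3 | step 10 | carboxylic acid from F2 (present as its tetrabutylammonium salt; not isolated) | CC(C)=CCC=1C(=O)C(C(=O)O)=C(O)[C@](CC=C(C)C)(C(C)(C)C(=C)C=O)C=1OC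
F4 | step 5 | 2-(trimethylsilyl)ethyl 2,6-dihydroxy-3,5-bis(3-methylbut-2-en-1-yl)-4-[(3-methylbut-2-en-1-yl)oxy]benzoate | C[Si](C)(C)CCOC(=O)c1c(O)c(CC=C(C)C)c(OCC=C(C)C)c(CC=C(C)C)c1O
F5 | step 5 | racemic 2-(trimethylsilyl)ethyl 2,4-dihydroxy-3-(2-methylbut-3-en-2-yl)-3,5-bis(3-methylbut-2-en-1-yl)-6-oxocyclohexa-1,4-diene-1-carboxylate | CC(C)=CCC=1C(=O)C(C(=O)OCC[Si](C)(C)C)=C(O)C(CC=C(C)C)(C(C)(C)C=C)C=1O
F6 | step 9 | (3S)-2-hydroxy-3-(4-hydroxy-2-methylbutan-2-yl)-4-methoxy-3,5-bis(3-methylbut-2-en-1-yl)-6-oxocyclohexa-1,4-diene-1-carboxylic acid (present as its tetrabutylammonium salt; not isolated) | CC(C)=CCC=1C(=O)C(C(=O)O)=C(O)[C@](CC=C(C)C)(C(C)(C)CCO)C=1OC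
F7 | step 9 | (4S)-2-[(dimethylamino)methyl]-3-hydroxy-4-(4-hydroxy-2-methylbutan-2-yl)-5-methoxy-4,6-bis(3-methylbut-2-en-1-yl)cyclohexa-2,5-dien-1-one | CC(C)=CCC=1C(=O)C(CN(C)C)=C(O)[C@](CC=C(C)C)(C(C)(C)CCO)C=1OC
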